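## Analysis of the target

Compound 20 is a 2,3-dihydro-1-benzofuran (a benzene ring fused to the dihydrofuran ring O1–C2–C3–C3a–C7a). C2 carries a 3-oxoprop-1-en-2-yl group, whose carbon C1' is a 1,1-disubstituted alkene carbon bearing the formyl group; C3 carries a 3-methylbutanoyloxy group; C5, para to O1, carries a 1-acyloxyethyl chain esterified with (R)-2-methylbutanoic acid. Of the four stereocentres, C2 (R) and C3 (S) are adjacent and trans on the five-membered ring. The side-chain carbinol carbon (R) and the α-carbon of the 2-methylbutanoate (R) are too far from the ring and from each other for any relay, so each needs its own source. The sensitive sites are the α-substituted acrolein (a Michael acceptor), the epimerisable α-centre of the 2-methylbutanoate, the side-chain ester on a para-alkoxybenzylic carbon, and above all the C3 ester: it is benzylic, activated by the ortho ring oxygen and flanked by the C2–H, so acid (ionisation) or base (vinylogous deprotonation once the enal is present) leads to the aromatic benzofuran. Two different esters also rule out any hydrolytic or strongly nucleophilic step once the first is in place. The hard part is to form the C2–C3 bond with control of both centres while C1' arrives in a form that can become the formyl-bearing alkene carbon without a late allylic C–H oxidation next to the labile C2–H. The strategy rests on C2: it bears both O1 and the alkene carbon C1' and is bonded to the carbinol carbon C3 on C3a, which is the pattern left when the oxygen-bearing γ-carbon of a 2-boryl allylcopper, generated from an O1-bound allene, adds to an ortho aldehyde, with boron on C1' as the masked formyl group. Because copper has to reach the carbonyl oxygen across a short, flat aryl tether, this closure is expected to put C1' and the C3 oxygen cis; the trans relationship is therefore made when the isovalerate is introduced at the benzylic C3 with inversion.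

## Retrosynthetic reasoning

**20 to 19.** The C1'–CHO bond is cut first. The enal is the most fragile part of 20 and would not pass a ketone reduction, a nucleophilic acylation catalyst or an alkoxide, so it is made last. Vinyl iodide 19 is its precursor, and the forward palladium-catalysed reductive carbonylation must insert one carbon at C1' faster than it reduces the C–I bond or the product.

**19 to 17.** The C1'–I bond is traced back to the C1'–B bond of 17 (through ate complex 18). Boron is kept until this point because it passes the cross-coupling, reduction and esterification steps that an iodide or an aldehyde would not. The forward step has to put iodine on the carbon that held boron without touching either ester.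

**17 to 15 and 16.** The side-chain ester is cut on the acyl side, which gives alcohol 15 and acid 16; 16 brings its stereocentre from the chiral pool. The coupling must be an acyl transfer, so that the carbinol C–O bond and its configuration stay intact, and mild enough not to epimerise 16.

**15 to 14.** The carbinol C–H bond is cut. No ring stereocentre can steer this remote centre, so it is set by catalyst-controlled transfer hydrogenation of aryl methyl ketone 14. The ketone is also the simplest way to attach the two-carbon chain.

**14 to 11 and 12.** The C5–C(acetyl) bond is cut to aryl bromide 11 and stannane 12 (through enol ether 13). Bromine para to O1 is an inert spectator through the base, copper and substitution steps before it. A tin partner is chosen because it needs no base, so the C–B bond does not transmetalate.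

**11 to 9 and 10.** The C3–O bond is cut on the alkyl side: the ester oxygen comes from acid 10 and displaces the activated hydroxyl group of the cis alcohol 9. This is where the trans relationship is made. The nucleophile enters C3 on the face opposite the C2 substituent, whether by direct displacement or through an ion pair.

**9 to 6 and 7.** The key disconnection cuts C2–C3 and C1'–B (O-boryl ether 8 is the form in which the product leaves the catalytic cycle). No other ring bond creates both stereocentres, the ring and the C1' handle in one event. The forward reaction must borylate the central allene carbon of 6 with diboron 7, add the resulting allylcopper through its γ-carbon to the aldehyde, and differentiate the two faces of the aldehyde.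

**6 to 1 and 2.** The allenyl ether is traced to the propargyl ether by base-mediated isomerisation, and the propargyl ether to phenol 1 and bromide 2. The aldehyde cannot be present in the base step, so it is carried as dimethyl acetal (4, then 5) and released afterwards (3 → 4 → 5 → 6). An acetal is preferred to a free benzylic alcohol, whose alkoxide could add to the allenyl ether.

## Alternatives that were turned down

**Alternative 1:** The benzene ring is dismantled: C3a–C7a, C4–C5 and C6–C7 are cut. This leaves an acyclic 1,6-diyne (a silyl-capped ynol ether on the C2 oxygen and a propargylic alkyne at C3) and an alkynyl methyl ketone. Forward, a ruthenium-catalysed [2+2+2] cycloaddition would build the arene and with it the dihydrofuran ring, giving trans-5-acetyl-3-(tert-butyldimethylsilyloxy)-2-isopropenyl-7-(trimethylsilyl)-2,3-dihydrobenzofuran A1.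
- For: C2 and C3 are set in an open chain, where an anti-diol pattern can be made by dependable methods. The trans relationship is not left to a ring closure and no inversion step is needed. The acetyl group arrives on C5 without aryl halide chemistry. On these points it is stronger than the chosen route.
- Against: the ynol ether of a secondary alcohol is laborious and fragile. The orientation of the unsymmetrical alkyne (acetyl at C5, not C6) depends on steric steering by the silyl cap, and the electron-poor alkyne can trimerise on its own. The C7 silyl group must be removed by protodesilylation next to an ionisable C3 oxygen. A1 has a methyl group where 20 has the formyl group, so a late allylic oxidation in competition with the C2–H remains.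
- Comparison: the diyne alone needs more steps than the whole precursor 6. The chosen route offers a four-step substrate and a C1' that leaves the key step already functionalised.

**Alternative 2:** C3a–C3 and O1–C2 are cut, which gives a brominated magnesium phenoxide and a small, dimethyl-substituted α,β-epoxy aldehyde. Forward, the phenoxide would add through its ortho carbon to the aldehyde, and the phenoxide oxygen would then open the epoxide at C2 in the exo mode, giving trans-5-bromo-2-(2-hydroxypropan-2-yl)-2,3-dihydrobenzofuran-3-ol A2 in one pot.
- For: two cheap partners and one operation; C2 comes from clean inversion of a preformed epoxide carbon; bromine is kept for the side chain. In cost and in brevity up to the ring it beats the chosen route.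
- Against: the configuration at C3 depends on the facial selectivity of an aryl addition to a labile α-epoxy aldehyde (chelation against Felkin control). The ortho-hydroxybenzyl alkoxide can collapse to a quinone methide. Above all, A2 carries a saturated hydroxy-isopropyl group: it has to be dehydrated regioselectively away from C2 and then oxidised at the allylic methyl group, both next to a C3 oxygen that eliminates easily.
- Comparison: the chosen route pays with an unproven cyclisation and an inversion step, but delivers C1' as an sp2 carbon bearing boron, one functional-group exchange away from the enal.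

**Alternative 3:** C2–C3 and O1–C2 are cut, so that a methallyl sulfonium ylide on a chiral sulfide and an O-silylated, acetyl-substituted salicylaldehyde remain. Forward, the ylide adds to the aldehyde to form the trans vinyl epoxide, fluoride frees the phenoxide, the phenoxide opens the epoxide at the allylic C2 with inversion, and the C3 alkoxide is acylated in the same flask, giving trans-5-acetyl-2-isopropenyl-2,3-dihydrobenzofuran-3-yl 3-methylbutanoate A3.
- For: A3 is the most advanced product of the three, with ring, trans relationship, acetyl group and isovalerate from one operation. On convergence and on the direct trans outcome it is stronger than the chosen route.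
- Against: allyl sulfonium ylides tend to rearrange by [2,3]-shift and give modest control of epoxide geometry and absolute configuration. The aryl methyl ketone is a second, enolisable electrophile. The phenoxide must attack C2 in the endo sense in competition with attack at the alkene terminus. A3 again ends with a methyl group on C1'.
- Comparison: the chosen route keeps the ketone out of the C–C bond-forming step, relies on a catalytic ligand-controlled addition, and fixes the attachment point of the formyl carbon with boron.

Key step: step 5

Assumption: the sense of asymmetric induction of the CuCl/bisphosphine catalyst on this substrate class cannot be assigned in advance; the route is written with (S,S)-Ph-BPE, and its commercially available antipode is used if the first run gives the mirror-image series.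

## Route

Step 1
Reactants: 1 5-bromo-2-hydroxybenzaldehyde; 2 3-bromoprop-1-yne (propargyl bromide)
Product: 3 5-bromo-2-(prop-2-yn-1-yloxy)benzaldehyde
Conditions: K2CO3, DMF, 25 °C
Reagents that add atoms: none
Why: Williamson ether synthesis: the phenoxide of 1, acidified by the ortho formyl group, displaces bromide from 2 in an SN2 reaction, and O-alkylation is the normal course in DMF.

Step 2
Reactants: 3 5-bromo-2-(prop-2-yn-1-yloxy)benzaldehyde
Product: 4 4-bromo-2-(dimethoxymethyl)-1-(prop-2-yn-1-yloxy)benzene
Conditions: HC(OMe)3, TsOH·H2O (1 mol %), MeOH, 25 °C; then Et3N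
Reagents that add atoms: trimethyl orthoformate, COC(OC)OC
Why: Acid-catalysed acetalisation with the orthoformate as water scavenger; it removes the only base-sensitive electrophile before the isomerisation, and neither the alkyne nor the aryl bromide reacts.

Step 3
Reactants: 4 4-bromo-2-(dimethoxymethyl)-1-(prop-2-yn-1-yloxy)benzene
Product: 5 4-bromo-2-(dimethoxymethyl)-1-(propa-1,2-dien-1-yloxy)benzene
Conditions: KOtBu (0.3 equiv), THF, 0 to 20 °C
Reagents that add atoms: none
Why: Base-catalysed propargyl-to-allenyl prototropic isomerisation of an aryl propargyl ether; with substoichiometric KOtBu at or below room temperature it stops at the allenyl ether, and the acetal, unlike a free aldehyde or a benzylic alkoxide, gives the base and the allene nothing to react with.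

Step 4
Reactants: 5 4-bromo-2-(dimethoxymethyl)-1-(propa-1,2-dien-1-yloxy)benzene
Product: 6 5-bromo-2-(propa-1,2-dien-1-yloxy)benzaldehyde
Conditions: PPTS (5 mol %), acetone–H2O (10:1), 20 °C
Reagents that add atoms: water, O
Why: Acetal hydrolysis under weak acid; the dimethyl acetal of an ortho-alkoxybenzaldehyde ionises to its oxocarbenium ion far faster than an aryl allenyl ether is protonated on carbon, so the allene should survive, and the aldehyde is filtered through Et3N-deactivated silica.

Step 5
Reactants: 6 5-bromo-2-(propa-1,2-dien-1-yloxy)benzaldehyde; 7 bis(pinacolato)diboron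
Product: 9 (2R,3R)-5-bromo-2-[1-(4,4,5,5-tetramethyl-1,3,2-dioxaborolan-2-yl)ethenyl]-2,3-dihydro-1-benzofuran-3-ol (2,3-cis), via O-boryl ether 8 (not isolated)
Conditions: CuCl (5 mol %), (S,S)-Ph-BPE (6 mol %), NaOtBu (10 mol %), THF, 0 to 22 °C; then aq. NH4Cl
Reagents that add atoms: none
Why: Proposed new method: the closest known reactions are the copper-catalysed enantioselective three-component coupling of monosubstituted allenes, B2(pin)2 and aldehydes to 2-boryl homoallylic alcohols and the cis-selective metal-catalysed cyclisations of allene-tethered aldehydes through allylmetal intermediates; an aryl allenyl ether with a tethered aldehyde has not been used, and the reasoning is that the same elementary steps apply. L*Cu–OtBu (L* = the bisphosphine) and 7 give L*Cu–B(pin), which adds across the unhindered terminal C=C of 6 on the face away from the aryloxy group, boron to the central carbon C1', to give the Z-configured 2-boryl allylcopper. Its oxygen-bearing γ-carbon C2 attacks the ortho aldehyde carbon C3 while copper binds the carbonyl oxygen in a six-membered Zimmerman–Traxler array; this forms C2–C3 and closes the dihydrofuran ring in the 5-exo-trig mode, and the copper alkoxide is released by 7 as 8, which aqueous work-up hydrolyses to 9. C3 is set by the aldehyde face that the chiral bisphosphine leaves open, and C2 follows from it: the three-atom aryl tether lets copper reach the carbonyl oxygen only when C1' and that oxygen lie on the same face of the forming ring (cis-fused chair, O1 axial, aryl carbon equatorial), so 2,3-cis is the expected relative configuration. The step needs chemoselectivity for the allene over the aldehyde and the aryl bromide, which the unsubstituted allene terminus and the use of only catalytic alkoxide should provide; γ-selectivity, which the tether enforces because α-attack would need a seven-membered ring; and enantioselectivity, which rests on the ligand alone.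

Step 6
Reactants: 9 (2R,3R)-5-bromo-2-[1-(4,4,5,5-tetramethyl-1,3,2-dioxaborolan-2-yl)ethenyl]-2,3-dihydro-1-benzofuran-3-ol; 10 3-methylbutanoic acid
Product: 11 (2R,3S)-5-bromo-2-[1-(4,4,5,5-tetramethyl-1,3,2-dioxaborolan-2-yl)ethenyl]-2,3-dihydro-1-benzofuran-3-yl 3-methylbutanoate (2,3-trans)
Conditions: PPh3, DIAD, THF, 0 to 20 °C
Reagents that add atoms: none
Why: Mitsunobu esterification: the carboxylate of 10 displaces the oxyphosphonium group of 9 with inversion at C3, which turns cis into trans and installs the isovalerate in the same step. Attack trans to the C2 substituent is also what an ion-pair pathway at this benzylic carbon would give, so both pathways should converge on 11.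

Step 7
Reactants: 11 (2R,3S)-5-bromo-2-[1-(4,4,5,5-tetramethyl-1,3,2-dioxaborolan-2-yl)ethenyl]-2,3-dihydro-1-benzofuran-3-yl 3-methylbutanoate; 12 tributyl(1-ethoxyethenyl)stannane
Product: 14 (2R,3S)-5-acetyl-2-[1-(4,4,5,5-tetramethyl-1,3,2-dioxaborolan-2-yl)ethenyl]-2,3-dihydro-1-benzofuran-3-yl 3-methylbutanoate, via enol ether 13 (not isolated)
Conditions: PdCl2(PPh3)2 (5 mol %), toluene, 90 °C; then 1 M HCl, THF, 0 °C
Reagents that add atoms: water, O
Why: Stille coupling of the aryl bromide with the 1-ethoxyvinyl stannane as acetyl equivalent, then hydrolysis of aryl enol ether 13, which is far more acid-labile than the C3 ester. Without base or fluoride the pinacol boronate does not transmetalate, and the non-polar solvent disfavours ionisation of the allylic C2–O1 bond by zerovalent palladium.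

Step 8
Reactants: 14 (2R,3S)-5-acetyl-2-[1-(4,4,5,5-tetramethyl-1,3,2-dioxaborolan-2-yl)ethenyl]-2,3-dihydro-1-benzofuran-3-yl 3-methylbutanoate
Product: 15 (2R,3S)-5-[(1R)-1-hydroxyethyl]-2-[1-(4,4,5,5-tetramethyl-1,3,2-dioxaborolan-2-yl)ethenyl]-2,3-dihydro-1-benzofuran-3-yl 3-methylbutanoate
Conditions: RuCl[(R,R)-TsDPEN](p-cymene) (1 mol %), HCO2H–Et3N (5:2), CH2Cl2, 25 °C
Reagents that add atoms: none
Why: Noyori asymmetric transfer hydrogenation of an aryl methyl ketone; the (R,R) catalyst delivers hydride to the face that gives the (R) carbinol (catalyst control, the ring stereocentres are too remote to interfere), and the alkenyl boronate and the ester are inert to the ruthenium hydride.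

Step 9
Reactants: 15 (2R,3S)-5-[(1R)-1-hydroxyethyl]-2-[1-(4,4,5,5-tetramethyl-1,3,2-dioxaborolan-2-yl)ethenyl]-2,3-dihydro-1-benzofuran-3-yl 3-methylbutanoate; 16 (2R)-2-methylbutanoic acid
Product: 17 (1R)-1-[(2R,3S)-3-[(3-methylbutanoyl)oxy]-2-[1-(4,4,5,5-tetramethyl-1,3,2-dioxaborolan-2-yl)ethenyl]-2,3-dihydro-1-benzofuran-5-yl]ethyl (2R)-2-methylbutanoate
Conditions: DCC, DMAP (10 mol %), CH2Cl2, 0 °C
Reagents that add atoms: none
Why: Steglich esterification (DCC activation, acyl transfer through the acylpyridinium ion); the carbinol C–O bond is not broken, so its configuration is kept, and low temperature with little DMAP should keep the α-centre of 16 from epimerising.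

Step 10
Reactants: 17 (1R)-1-[(2R,3S)-3-[(3-methylbutanoyl)oxy]-2-[1-(4,4,5,5-tetramethyl-1,3,2-dioxaborolan-2-yl)ethenyl]-2,3-dihydro-1-benzofuran-5-yl]ethyl (2R)-2-methylbutanoate
Product: 19 (1R)-1-[(2S,3S)-2-(1-iodoethenyl)-3-[(3-methylbutanoyl)oxy]-2,3-dihydro-1-benzofuran-5-yl]ethyl (2R)-2-methylbutanoate, via methoxyboronate salt 18 (not isolated)
Conditions: NaOMe (1.1 equiv), THF–MeOH, −78 °C; then I2 (1.1 equiv), −78 to −40 °C; aq. Na2S2O3
Reagents that add atoms: iodine, II
Why: Base-promoted iododeboronation of an alkenylboronate: methoxide turns the trigonal boronate into electron-rich ate complex 18, iodine adds to its C=C bond, and boron leaves together with the terminal iodide, so iodine ends on C1'. One equivalent of methoxide at −78 °C is bound by boron before it can reach the esters; C2 is not touched and its descriptor changes to S only because iodine outranks C3.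

Step 11
Reactants: 19 (1R)-1-[(2S,3S)-2-(1-iodoethenyl)-3-[(3-methylbutanoyl)oxy]-2,3-dihydro-1-benzofuran-5-yl]ethyl (2R)-2-methylbutanoate
Product: 20 (1R)-1-[(2R,3S)-3-[(3-methylbutanoyl)oxy]-2-(3-oxoprop-1-en-2-yl)-2,3-dihydro-1-benzofuran-5-yl]ethyl (2R)-2-methylbutanoate
Conditions: Pd(PPh3)4 (5 mol %), CO (1 atm), Bu3SnH (1.1 equiv, slow addition), THF, 50 °C
Reagents that add atoms: carbon monoxide, [C-]#[O+]
Why: Palladium-catalysed reductive carbonylation (formylation) of a vinyl iodide: oxidative addition, CO insertion to the acylpalladium iodide, hydride transfer from tin and reductive elimination. Slow addition of Bu3SnH keeps direct reduction of the vinylpalladium species and conjugate reduction of the enal behind, and the neutral medium spares both esters and C2.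

## Compound list

1 | 5-bromo-2-hydroxybenzaldehyde | O=Cc1cc(Br)ccc1O | starting material
2 | 3-bromoprop-1-yne (propargyl bromide) | C#CCBr | starting material
3 | 5-bromo-2-(prop-2-yn-1-yloxy)benzaldehyde | O=Cc1cc(Br)ccc1OCC#C | intermediate
4 | 4-bromo-2-(dimethoxymethyl)-1-(prop-2-yn-1-yloxy)benzene | COC(OC)c1cc(Br)ccc1OCC#C | intermediate
5 | 4-bromo-2-(dimethoxymethyl)-1-(propa-1,2-dien-1-yloxy)benzene | COC(OC)c1cc(Br)ccc1OC=C=C | intermediate
6 | 5-bromo-2-(propa-1,2-dien-1-yloxy)benzaldehyde | C=C=COc1ccc(Br)cc1C=O | intermediate
7 | bis(pinacolato)diboron | CC1(C)OB(OC1(C)C)B1OC(C)(C)C(C)(C)O1 | starting material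
8 | 2-{[(2R,3R)-5-bromo-2-[1-(4,4,5,5-tetramethyl-1,3,2-dioxaborolan-2-yl)ethenyl]-2,3-dihydro-1-benzofuran-3-yl]oxy}-4,4,5,5-tetramethyl-1,3,2-dioxaborolane | C=C(B1OC(C)(C)C(C)(C)O1)[C@H]1Oc2ccc(Br)cc2[C@H]1OB1OC(C)(C)C(C)(C)O1 | intermediate
9 | (2R,3R)-5-bromo-2-[1-(4,4,5,5-tetramethyl-1,3,2-dioxaborolan-2-yl)ethenyl]-2,3-dihydro-1-benzofuran-3-ol (2,3-cis) | C=C(B1OC(C)(C)C(C)(C)O1)[C@H]1Oc2ccc(Br)cc2[C@H]1O | intermediate
10 | 3-methylbutanoic acid | CC(C)CC(=O)O | starting material
11 | (2R,3S)-5-bromo-2-[1-(4,4,5,5-tetramethyl-1,3,2-dioxaborolan-2-yl)ethenyl]-2,3-dihydro-1-benzofuran-3-yl 3-methylbutanoate (2,3-trans) | C=C(B1OC(C)(C)C(C)(C)O1)[C@H]1Oc2ccc(Br)cc2[C@@H]1OC(=O)CC(C)C | intermediate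
12 | tributyl(1-ethoxyethenyl)stannane | CCCC[Sn](CCCC)(CCCC)C(=C)OCC | starting material
13 | (2R,3S)-5-(1-ethoxyethenyl)-2-[1-(4,4,5,5-tetramethyl-1,3,2-dioxaborolan-2-yl)ethenyl]-2,3-dihydro-1-benzofuran-3-yl 3-methylbutanoate | C=C(B1OC(C)(C)C(C)(C)O1)[C@H]1Oc2ccc(C(=C)OCC)cc2[C@@H]1OC(=O)CC(C)C | intermediate
14 | (2R,3S)-5-acetyl-2-[1-(4,4,5,5-tetramethyl-1,3,2-dioxaborolan-2-yl)ethenyl]-2,3-dihydro-1-benzofuran-3-yl 3-methylbutanoate | C=C(B1OC(C)(C)C(C)(C)O1)[C@H]1Oc2ccc(C(C)=O)cc2[C@@H]1OC(=O)CC(C)C | intermediate
15 | (2R,3S)-5-[(1R)-1-hydroxyethyl]-2-[1-(4,4,5,5-tetramethyl-1,3,2-dioxaborolan-2-yl)ethenyl]-2,3-dihydro-1-benzofuran-3-yl 3-methylbutanoate | C=C(B1OC(C)(C)C(C)(C)O1)[C@H]1Oc2ccc([C@@H](C)O)cc2[C@@H]1OC(=O)CC(C)C | intermediate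
16 | (2R)-2-methylbutanoic acid | CC[C@@H](C)C(=O)O | starting material
17 | (1R)-1-[(2R,3S)-3-[(3-methylbutanoyl)oxy]-2-[1-(4,4,5,5-tetramethyl-1,3,2-dioxaborolan-2-yl)ethenyl]-2,3-dihydro-1-benzofuran-5-yl]ethyl (2R)-2-methylbutanoate | C=C(B1OC(C)(C)C(C)(C)O1)[C@H]1Oc2ccc([C@@H](C)OC(=O)[C@H](C)CC)cc2[C@@H]1OC(=O)CC(C)C | intermediate
18 | sodium methoxy ate complex of 17 (methoxide bound to boron) | [Na+].CO[B-]1(OC(C)(C)C(C)(C)O1)C(=C)[C@H]1Oc2ccc([C@@H](C)OC(=O)[C@H](C)CC)cc2[C@@H]1OC(=O)CC(C)C | intermediate
19 | (1R)-1-[(2S,3S)-2-(1-iodoethenyl)-3-[(3-methylbutanoyl)oxy]-2,3-dihydro-1-benzofuran-5-yl]ethyl (2R)-2-methylbutanoate (2,3-trans) | C=C(I)[C@H]1Oc2ccc([C@@H](C)OC(=O)[C@H](C)CC)cc2[C@@H]1OC(=O)CC(C)C | intermediate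
20 | (1R)-1-[(2R,3S)-3-[(3-methylbutanoyl)oxy]-2-(3-oxoprop-1-en-2-yl)-2,3-dihydro-1-benzofuran-5-yl]ethyl (2R)-2-methylbutanoate | C=C(C=O)[C@H]1Oc2ccc([C@@H](C)OC(=O)[C@H](C)CC)cc2[C@@H]1OC(=O)CC(C)C | target

## Step count and least certain steps

Total step count: 11. Longest linear sequence: 11 steps (1 to 20).

**Step 5 (key step, proposed new method).** The most likely failure is weak control by the ligand: the intramolecular addition is fast and the two enantiomeric cis-fused chairs differ only through the distant bisphosphine, so the enantiomeric purity may be low. The copper–boryl species may also add directly to the aldehyde carbonyl before the allene inserts. Partial reaction through the E-allylcopper would leak into the trans series and lower the diastereomeric purity.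

Fallback with known reactions only, setting out from 1 and returning at 11:
- 1 is silylated (iPr3SiCl, imidazole, DMF) to 5-bromo-2-[(triisopropylsilyl)oxy]benzaldehyde F1.
- Horner–Wadsworth–Emmons olefination with diethyl [3-(trimethylsilyl)prop-2-yn-1-yl]phosphonate (LiN(SiMe3)2, THF, −78 to 0 °C) gives the E-enyne [(3E)-4-{5-bromo-2-[(triisopropylsilyl)oxy]phenyl}but-3-en-1-yn-1-yl]trimethylsilane F2.
- Shi epoxidation with the enantiomer of the fructose-derived ketone (KHSO5 as Oxone, K2CO3, MeCN–dimethoxymethane–aqueous buffer, 0 °C), which attacks the alkene and leaves the alkyne, gives (2S,3S)-2-{5-bromo-2-[(triisopropylsilyl)oxy]phenyl}-3-[(trimethylsilyl)ethynyl]oxirane F3.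
- Bu4NF in THF removes both silyl groups, and the freed phenoxide opens the trans epoxide at the propargylic carbon with inversion, the ring closure known from sulfur-ylide annulations of salicylaldehydes. This gives (2R,3S)-5-bromo-2-ethynyl-2,3-dihydro-1-benzofuran-3-ol F4.
- α-Selective copper-catalysed protoboration of the terminal alkyne ((SIMes)CuCl, NaOtBu, 7, MeOH, THF, −50 to −15 °C; the propargylic oxygen directs boron to the internal carbon) gives (2R,3S)-5-bromo-2-[1-(4,4,5,5-tetramethyl-1,3,2-dioxaborolan-2-yl)ethenyl]-2,3-dihydro-1-benzofuran-3-ol F5, the trans alcohol.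
- F5 is esterified with 10 (DCC, DMAP, CH2Cl2, 0 °C), without inversion, to 11.

**Step 6.** The oxyphosphonium intermediate sits on a benzylic carbon activated by the ortho ring oxygen. It may ionise and lose the C2 proton, which is dehydrative aromatisation to the benzofuran, faster than the weakly acidic aliphatic acid captures it.

Fallback, from 9 back to 11: the inversion is separated from the introduction of the isovalerate. 9 is treated with 4-nitrobenzoic acid, PPh3 and DIAD in toluene at −20 °C; the much more acidic partner protonates the betaine and captures the oxyphosphonium ion faster. This gives (2R,3S)-5-bromo-2-[1-(4,4,5,5-tetramethyl-1,3,2-dioxaborolan-2-yl)ethenyl]-2,3-dihydro-1-benzofuran-3-yl 4-nitrobenzoate F6. Methanolysis (K2CO3, MeOH, 0 °C) gives the trans alcohol F5, and esterification with 10 (DCC, DMAP) gives 11.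

**Step 10.** Free methoxide may transesterify one of the two esters before it is bound by boron, or iodine may substitute the alkoxy-activated arene at C7 instead of reacting with the ate complex.

Fallback, from 17 back to 19: 17 is converted with KHF2 in MeOH–H2O into potassium {1-[(2R,3S)-3-[(3-methylbutanoyl)oxy]-5-[(1R)-1-{[(2R)-2-methylbutanoyl]oxy}ethyl]-2,3-dihydro-1-benzofuran-2-yl]ethenyl}trifluoroborate F7, an isolable salt. Oxidative iodination with NaI and TsN(Cl)Na (chloramine-T) in THF–H2O at 20 °C, without alkoxide, then gives 19.

**Step 11.** Hydride may be transferred from tin to the vinylpalladium iodide before CO inserts, which simply reduces the C–I bond. The tin hydride may reduce the enal in the conjugate sense. Zerovalent palladium may open the allylic C2–O1 bond once the iodide is used up.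

Fallback, from 19 back to 20: the carbon is introduced at the alcohol oxidation level without any hydride. Stille coupling of 19 with (tributylstannyl)methanol (Pd(PPh3)4, dioxane, 80 °C) gives (1R)-1-[(2R,3S)-2-(3-hydroxyprop-1-en-2-yl)-3-[(3-methylbutanoyl)oxy]-2,3-dihydro-1-benzofuran-5-yl]ethyl (2R)-2-methylbutanoate F8. Oxidation of this allylic alcohol with MnO2 in CH2Cl2 at 20 °C gives 20.

## Further compounds

F1 | step 5 | 5-bromo-2-[(triisopropylsilyl)oxy]benzaldehyde | O=Cc1cc(Br)ccc1O[Si](C(C)C)(C(C)C)C(C)C
F2 | step 5 | [(3E)-4-{5-bromo-2-[(triisopropylsilyl)oxy]phenyl}but-3-en-1-yn-1-yl]trimethylsilane | C[Si](C)(C)C#C/C=C/c1cc(Br)ccc1O[Si](C(C)C)(C(C)C)C(C)C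
F3 | step 5 | (2S,3S)-2-{5-bromo-2-[(triisopropylsilyl)oxy]phenyl}-3-[(trimethylsilyl)ethynyl]oxirane | C[Si](C)(C)C#C[C@@H]1O[C@H]1c1cc(Br)ccc1O[Si](C(C)C)(C(C)C)C(C)C
F4 | step 5 | (2R,3S)-5-bromo-2-ethynyl-2,3-dihydro-1-benzofuran-3-ol | C#C[C@H]1Oc2ccc(Br)cc2[C@@H]1O
F5 | step 5 | (2R,3S)-5-bromo-2-[1-(4,4,5,5-tetramethyl-1,3,2-dioxaborolan-2-yl)ethenyl]-2,3-dihydro-1-benzofuran-3-ol (2,3-trans) | C=C(B1OC(C)(C)C(C)(C)O1)[C@H]1Oc2ccc(Br)cc2[C@@H]1O
F6 | step 6 | (2R,3S)-5-bromo-2-[1-(4,4,5,5-tetramethyl-1,3,2-dioxaborolan-2-yl)ethenyl]-2,3-dihydro-1-benzofuran-3-yl 4-nitrobenzoate | C=C(B1OC(C)(C)C(C)(C)O1)[C@H]1Oc2ccc(Br)cc2[C@@H]1OC(=O)c1ccc(cc1)[N+](=O)[O-]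
F7 | step 10 | potassium {1-[(2R,3S)-3-[(3-methylbutanoyl)oxy]-5-[(1R)-1-{[(2R)-2-methylbutanoyl]oxy}ethyl]-2,3-dihydro-1-benzofuran-2-yl]ethenyl}trifluoroborate | [K+].F[B-](F)(F)C(=C)[C@H]1Oc2ccc([C@@H](C)OC(=O)[C@H](C)CC)cc2[C@@H]1OC(=O)CC(C)C
F8 | step 11 | (1R)-1-[(2R,3S)-2-(3-hydroxyprop-1-en-2-yl)-3-[(3-methylbutanoyl)oxy]-2,3-dihydro-1-benzofuran-5-yl]ethyl (2R)-2-methylbutanoate | C=C(CO)[C@H]1Oc2ccc([C@@H](C)OC(=O)[C@H](C)CC)cc2[C@@H]1OC(=O)CC(C)C
A1 | alternative 1 | trans-5-acetyl-3-(tert-butyldimethylsilyloxy)-2-isopropenyl-7-(trimethylsilyl)-2,3-dihydrobenzofuran | C=C(C)[C@H]1Oc2c([Si](C)(C)C)cc(C(C)=O)cc2[C@@H]1O[Si](C)(C)C(C)(C)C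
A2 | alternative 2 | trans-5-bromo-2-(2-hydroxypropan-2-yl)-2,3-dihydrobenzofuran-3-ol | CC(C)(O)[C@H]1Oc2ccc(Br)cc2[C@@H]1O
A3 | alternative 3 | trans-5-acetyl-2-isopropenyl-2,3-dihydrobenzofuran-3-yl 3-methylbutanoate | C=C(C)[C@H]1Oc2ccc(C(C)=O)cc2[C@@H]1OC(=O)CC(C)C
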